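## Analysis of the target

Ring atoms are numbered C1 (methyl-bearing alkene carbon), C2 (=CH), C3 (carbinol), C4 (isopropyl), C5 (ester carbinol), C6 (CH2), C7 (methyl-bearing alkene carbon), C8 (=CH), C9, C10.

- Target 22 is a ten-membered carbocycle with two trisubstituted alkenes, C1=C2 and C7=C8, both Z (the ring carbons are cis on each), and a 4-hydroxybenzoate on O5.
- The three stereocentres are contiguous, C3 (S), C4 (S) and C5 (R). The two oxygens are 1,3-syn and the isopropyl group is anti to each along the C3–C4–C5 zigzag, so in the idealised planar ring all three substituents lie on one face.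
- Sensitive points are the secondary allylic alcohol at C3 (ionisation, transposition), the monoester of a syn-1,3-diol (acyl migration from O5 to O3 under base), the free phenol, and the (Z,Z)-cyclodeca-1,5-diene, which cyclises across the ring under acid.
- The difficulty is threefold: a ten-membered ring is among the hardest sizes to close directly, the two Z-trisubstituted alkenes must hold a fixed 1,5-relationship, and the stereotriad sits on a mobile ring on which two similar secondary hydroxyls must be told apart.
- The feature the plan rests on: if C4 and C5 are taken out and C3 is joined to C6, the remaining atoms C1, C2, C3, C6, C7, C8, C9, C10 with methyls on C1 and C7 are exactly the ring of diene 1, cis alkenes included.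
- The target is therefore the eight-membered ring of 1 with a two-carbon unit spliced between a carbonyl carbon (C3) and its α-carbon (C6). Such a splice delivers C3 and C5 as a 1,3-diketone, the oxidation pattern from which the syn-diol monoester follows by two reductions.

## Retrosynthetic reasoning

**22 from 21.** The last bond cut is the phenolic O–Si bond. An aryl silyl ether is removed by buffered fluoride under conditions that leave the syn-diol monoester and the allylic alcohol alone.

**21 from 20.** The C3–H bond is removed, returning the allylic alcohol to the enone carbonyl. An enone is a good substrate for oxazaborolidine-catalysed 1,2-reduction. Placing this reduction after the acylation means that O5 already carries the ester when O3 is created, so the two hydroxyls never have to be distinguished.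

**20 from 15 and 19.** The ester C–O bond is cut. Hydroxy ketone 15 has a single hydroxyl, so acylation with aroyl chloride 19 (from protected acid 18, from 16) is unambiguous.

**15 from 14.** The C5–H bond is removed. In diketone 14 the carbon C4 lies between two carbonyls and is configurationally labile, so one enantioselective reduction of C5 under dynamic kinetic resolution can set C5 and C4 together. The forward step must reduce the non-conjugated C5 carbonyl and leave the enone carbonyl C3.

**14 from 11 (key disconnection).** C3 is reconnected to C6 in the aldol sense, the C5 enolate carbon C6 adding to the C3 carbonyl. This folds the ten-membered ring into the 4/8 bicycle 11, a 3-silyloxycyclobutanone. The cut is made here and nowhere else because it is the only one that converts the medium ring into the ring of 1. Forward, loss of cyclobutane strain drives the opening, no ring-closing event is needed, and both alkene geometries are inherited.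

**11 from 8 and 10.** The bonds C3–C4 and C5–C6 are cut, a retro-[2+2] that gives silyl enol ether 8 and ketene 10, the latter generated from acid chloride 9. The polarity is the natural one: the nucleophilic carbon C6 of the enol ether joins the ketene carbonyl carbon.

**8 from 6.** The O–Si bond is cut. Dienone 6 must be enolised toward C6, its α′ position, which is also allylic to C7=C8.

**6 from 5, 2 and 1.** The carbonyl must sit on the ring CH2 next to the =CH end of one alkene of 1. Direct allylic oxidation of 1 was set aside: the diene has two kinds of ring CH2 and two allylic methyls, ene-type oxidants prefer the wrong kind, and radical-type oxidants go on to attack C6 once it is doubly activated. Instead each step has only one possible regiochemical outcome: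
- 6 arises by chromium-mediated oxidative 1,3-transposition of tertiary allylic alcohol 5;
- 5 arises from epoxide 2 by opening with a selenium nucleophile at the less substituted carbon, followed by selenoxide elimination toward the only available hydrogens;
- 2 is the mono-epoxide of the C2-symmetric diene 1.

## Alternatives that were turned down

**Alternative 1:** The ring is cut at C9–C10.
- Forward step: the open-chain bromo sulfone A2 is treated with LiN(SiMe3)2 at high dilution. The sulfonyl-stabilised allylic carbanion at C9 displaces the primary allylic bromide at C10 and gives the cyclic sulfone A1, whose sulfonyl group is then removed reductively.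
- For it: the C3–C5 triad is built in an open chain by well-established acyclic stereocontrol and carried through protected. Sulfone alkylation is a proven way to close terpenoid rings.
- Against it: a ten-membered ring is closed directly, so oligomerisation competes. The ambident allyl sulfone anion can alkylate through C7 and close an eight-membered ring, and the bromide can react in the SN2′ sense at C2. The Z geometry of C7=C8 is at risk both in the delocalised anion and in the reductive removal of the allylic sulfone, which can also shift the alkene to C8=C9. Both Z-trisubstituted alkenes must first be made in the chain, and after A1 four more operations remain (desulfonylation, ether cleavage at O5, acylation, desilylation).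
- Comparison: this route is stronger on the stereotriad. The chosen route offers a ring and two alkene geometries bought ready-made, no ring-closing step, and roughly half the length.

**Alternative 2:** The C3–C4 bond is cut in the retro-[2,3]-Wittig sense, leading to the thirteen-membered diallyl ether A4.
- Forward step: n-BuLi deprotonates the O–CH2 group at C3, and the α-oxy allyl anion attacks C4 of the other allyl unit. The ether contracts to the carbocycle A3, which has a free C3 hydroxyl and a C4 isopropenyl group.
- For it: a thirteen-membered ether is easier to close than a ten-membered carbocycle. The concerted five-centre transition state forms C3–C4 and fixes the C3/C4 relationship in one event, with chirality relayed from C5.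
- Against it: A4 has two nearly equivalent allylic O–CH2 groups (C3 and C12). Deprotonation at the wrong one gives an isomeric contraction, and [1,2]-shifts compete. A3 carries C5 in the wrong configuration and an isopropenyl group, so O3 must be protected, O5 freed and esterified with inversion at a hindered centre, the 1,1-disubstituted alkene hydrogenated selectively beside two trisubstituted ones (RhCl(PPh3)3), and O3 released. A4 itself needs two Z-trisubstituted allylic units and a macrocyclic etherification.
- Comparison: it is the stronger plan for the C3/C4 relationship. The chosen route offers a much shorter path and a ring-forming event with no positional ambiguity of this kind.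

**Alternative 3:** C3 is reconnected to C7 across the ring, giving the cis-fused hydroazulene mesylate A6.
- Forward step: KH forms the tertiary alkoxide at C3, the C3–C7 bond breaks anti-periplanar to the C8 mesylate, and the cyclodecadienone A5 is unveiled by Grob fragmentation.
- For it: like the chosen plan it makes the medium ring by cleaving a bicycle. It is stereospecific, the Z geometry of C7=C8 following from the anti-periplanar arrangement, and C4 and C5 are fixed on a rigid bicycle before the flexible ring exists.
- Against it: A6 needs five stereocentres, including a quaternary bridgehead (C7) and a tertiary allylic alcohol (C3), with the C8 sulfonate in the one configuration that is anti-periplanar to C3–C7. Selective mesylation of a hindered secondary hydroxyl next to a quaternary carbon beside a tertiary allylic alcohol is delicate, and the hydroazulene would take well over ten steps. After A5, the C3 reduction and the exchange of the O5 ether for the ester, with temporary protection of O3, add four or five more.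
- Comparison: this route is stronger exactly where the chosen one is weakest, in the security of the C4/C5 configuration and in mechanistically enforced alkene geometry. The chosen route reaches its fragmentation precursor 11 in five steps from a commodity diene and needs no protecting group on the ring.

Key step: step 6

## Remarks on the chemistry

- Commercial 1 usually contains some of the 1,6-dimethyl isomer. It is assumed that isomerically pure 1 is used, or that the isomer is removed by chromatography at the stage of 2 or 6.
- The sense of induction of the transfer-hydrogenation catalyst on this non-aromatic ketone is assigned on steric grounds (branched C4 side away from the η6-arene). Should the opposite sense be found, the (R,R)-ligand is used with nothing else changed.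
- (S,S)-TsDPEN is the monoanion of (1S,2S)-N-(4-toluenesulfonyl)-1,2-diphenylethane-1,2-diamine. Cis and trans for ring substituents refer to the idealised planar ring.

## Route

Step 1
Reactants: 1 (1Z,5Z)-1,5-dimethylcycloocta-1,5-diene
Product: 2 rac-(4Z)-1,5-dimethyl-9-oxabicyclo[6.1.0]non-4-ene (cis-epoxide)
Conditions: mCPBA (0.9 equiv), CH2Cl2, 0 °C
Reagents that add atoms: 3-chloroperoxybenzoic acid, O=C(OO)c1cccc(Cl)c1
Why: Peracid (Prilezhaev) epoxidation; the two alkenes of 1 are equivalent, so mono-epoxidation can give only one compound, and a slight deficit of peracid at 0 °C limits bis-epoxide and acid-induced transannular reactions. Syn addition to a cis ring alkene gives the cis-epoxide as a racemate.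

Step 2
Reactants: 2 rac-(4Z)-1,5-dimethyl-9-oxabicyclo[6.1.0]non-4-ene
Product: 5 rac-(2Z,5Z)-1,5-dimethylcycloocta-2,5-dien-1-ol, via hydroxy selenide 3 (not isolated), via selenoxide 4 (not isolated)
Conditions: (PhSe)2, NaBH4, EtOH, reflux; then 30% H2O2, THF, 0 °C to rt
Reagents that add atoms: none
Why: Epoxide-to-allylic-alcohol transposition by selenide opening and selenoxide syn elimination: benzeneselenolate attacks the less substituted epoxide carbon C2 in an SN2 reaction, and the selenoxide can only eliminate toward C3 because C1 bears no hydrogen. The product is the tertiary allylic alcohol with a cis C2=C3 ring alkene; its single stereocentre is lost in the next step.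

Step 3
Reactants: 5 rac-(2Z,5Z)-1,5-dimethylcycloocta-2,5-dien-1-ol
Product: 6 (2Z,6Z)-3,7-dimethylcycloocta-2,6-dien-1-one
Conditions: pyridinium chlorochromate (C5H5NH[CrO3Cl], 2 equiv), Celite, CH2Cl2, rt
Reagents that add atoms: pyridinium chlorochromate, [O-][Cr](=O)(=O)Cl.c1cc[nH+]cc1
Why: Babler–Dauben oxidative transposition: the chromate ester of the tertiary allylic alcohol undergoes a [3,3] shift to the secondary allylic chromate at C3, which is oxidised to the ketone while the C1=C2 alkene is restored (cis, as the eight-membered ring requires). The carbonyl is thereby placed regiospecifically on the CH2 next to the =CH terminus.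

Step 4
Reactants: 6 (2Z,6Z)-3,7-dimethylcycloocta-2,6-dien-1-one
Product: 8 trimethyl[(3,7-dimethylcycloocta-1,3,7-trien-1-yl)oxy]silane (all ring alkenes cis), via lithium dienolate 7 (not isolated)
Conditions: LiN(iPr)2, THF, −78 °C; Me3SiCl, Et3N, −78 to 0 °C; cold pentane work-up
Reagents that add atoms: chlorotrimethylsilane, C[Si](C)(C)Cl
Why: Kinetic enolisation and O-silylation: at −78 °C the amide base removes the α′ proton at C6, which is flanked by the carbonyl and the C7=C8 alkene, faster than a γ proton of the enone. The silyloxy triene is kept at or below room temperature because cycloocta-1,3,5-trienes electrocyclise on heating.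

Step 5
Reactants: 8 trimethyl[(3,7-dimethylcycloocta-1,3,7-trien-1-yl)oxy]silane; 9 3-methylbutanoyl chloride (isovaleryl chloride)
Product: 11 rac-3,7-dimethyl-10-(propan-2-yl)-1-[(trimethylsilyl)oxy]bicyclo[6.2.0]deca-2,6-dien-9-one (cis-fused, isopropyl trans to the silyloxy group), via isopropylketene 10 (not isolated)
Conditions: Et3N (3 equiv), hexane, 25–30 °C, slow addition of 9 (2.5 equiv); filtration, Et3N-deactivated silica
Reagents that add atoms: none
Why: Thermal ketene–silyl enol ether [2+2] cycloaddition: the nucleophilic carbon C6 joins the ketene carbonyl carbon (C5) and C3 joins the ketene terminus (C4), the usual 3-silyloxycyclobutanone regiochemistry. Suprafacial addition to the cis ring alkene gives the cis fusion, and the larger ketene substituent is expected on the face of the eight-membered ring, which is immaterial because C4 is epimerised later. Slow addition in hexane keeps the ketene concentration low so that cycloaddition can compete with dimerisation.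

Step 6
Reactants: 11 rac-3,7-dimethyl-10-(propan-2-yl)-1-[(trimethylsilyl)oxy]bicyclo[6.2.0]deca-2,6-dien-9-one
Product: 14 (4Z,8Z)-5,9-dimethyl-2-(propan-2-yl)cyclodeca-4,8-diene-1,3-dione, via cyclobutanolate 12 (not isolated), via ring-opened enolate 13 (not isolated)
Conditions: Bu4NF (1.1 equiv), AcOH (1.1 equiv), THF, −40 to 0 °C; pH 7 phosphate buffer
Reagents that add atoms: none
Why: Fluoride attacks silicon of the tertiary silyl ether and frees the C3 alkoxide 12. The alkoxide oxygen forms the C3 carbonyl while the electron pair of the C3–C6 bond, which is α,β to the cyclobutanone carbonyl, moves onto C6–C5–O to give enolate 13; this retro-aldol step is driven by release of the cyclobutane strain, and acetic acid then protonates 13 to diketone 14. The closest known reaction type is the two-carbon ring expansion of cycloalkanones by retro-aldol opening of the [2+2] adducts of ketenes and their silyl enol ethers to cycloalkane-1,3-diones. No ring is closed: the ten-membered ring appears because the bond common to the four- and eight-membered rings is cut. No stereocentre is formed; C3 becomes trigonal, C6 becomes a methylene, and C4 becomes freely epimerisable between two carbonyls. The selectivity required is scission of C3–C6 and not of C3–C4, both being β-bonds of the same aldolate: the negative charge building up at C6 is allylic to the C7=C8 π bond, with which the breaking bond can align in the folded bicycle, whereas C4 is a secondary centre destabilised by its isopropyl group, and cleavage of the ring-fusion bond is also the normal course of the parent ring expansion. One equivalent of acetic acid and a temperature at or below 0 °C keep the enolate concentration low, so that reprotonation at C8 (which would move C7=C8 into conjugation) and transannular Michael addition of C6 to C1 of the enone are suppressed. Sigmatropic alternatives open to an alkenylcyclobutanolate ([1,3] or oxy-Cope shifts) need higher temperatures than this carbonyl-assisted fragmentation.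

Step 7
Reactants: 14 (4Z,8Z)-5,9-dimethyl-2-(propan-2-yl)cyclodeca-4,8-diene-1,3-dione
Product: 15 (2Z,6Z,9R,10R)-9-hydroxy-3,7-dimethyl-10-(propan-2-yl)cyclodeca-2,6-dien-1-one
Conditions: RuCl(p-cymene)[(S,S)-TsDPEN] (2 mol%), HCO2H/Et3N (5:2), CH2Cl2, 25 °C
Reagents that add atoms: none
Why: Noyori–Ikariya asymmetric transfer hydrogenation run as a dynamic kinetic resolution of a 2-alkyl-1,3-diketone: C4–H lies between two carbonyls and epimerises quickly in the formic acid/triethylamine medium, and the non-conjugated C5 carbonyl is more electrophilic than the enone carbonyl C3, so only C5 is reduced. The catalyst is expected to expose the Si face of C5 (unbranched C6 next to the η6-arene, branched C4 in the open quadrant), which gives 9R. Of the two equilibrating C4 epimers, the one that lets hydride approach anti to the C4–C3 ring bond and past C4–H (Felkin–Anh arrangement, the control that gives cis-2-alkylcycloalkanols) should react faster, so the hydroxyl ends cis to the isopropyl group (10R).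

Step 8
Reactants: 16 4-hydroxybenzoic acid
Product: 18 4-[(tert-butyldimethylsilyl)oxy]benzoic acid, via bis-silyl derivative 17 (not isolated)
Conditions: TBSCl (2.4 equiv), imidazole, DMF, rt; then AcOH/THF/H2O, rt
Reagents that add atoms: tert-butylchlorodimethylsilane, CC(C)(C)[Si](C)(C)Cl
Why: Exhaustive silylation followed by selective hydrolysis of the far more labile silyl ester; the aryl silyl ether survives mild aqueous acid. Standard protecting-group chemistry.

Step 9
Reactants: 18 4-[(tert-butyldimethylsilyl)oxy]benzoic acid; 15 (2Z,6Z,9R,10R)-9-hydroxy-3,7-dimethyl-10-(propan-2-yl)cyclodeca-2,6-dien-1-one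
Product: 20 (1R,3Z,7Z,10R)-3,7-dimethyl-9-oxo-10-(propan-2-yl)cyclodeca-3,7-dien-1-yl 4-[(tert-butyldimethylsilyl)oxy]benzoate, via acid chloride 19 (not isolated)
Conditions: 18, (COCl)2, cat. DMF, CH2Cl2, 0 °C, evaporate; then 15, pyridine, cat. DMAP, CH2Cl2, 0 °C to rt
Reagents that add atoms: none
Why: Acid chloride formation through the Vilsmeier-type chloroiminium species, then DMAP-catalysed acylation of the only hydroxyl present, which fixes the ester on O5 before O3 exists. A weak amine base at 0 °C avoids epimerisation at C4 and β-elimination of the new β-acyloxy ketone; the configurations at C4 and C5 are untouched.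

Step 10
Reactants: 20 (1R,3Z,7Z,10R)-3,7-dimethyl-9-oxo-10-(propan-2-yl)cyclodeca-3,7-dien-1-yl 4-[(tert-butyldimethylsilyl)oxy]benzoate
Product: 21 (1R,3Z,7Z,9S,10S)-9-hydroxy-3,7-dimethyl-10-(propan-2-yl)cyclodeca-3,7-dien-1-yl 4-[(tert-butyldimethylsilyl)oxy]benzoate
Conditions: 1-methyl-3,3-diphenyltetrahydro-1H,3H-pyrrolo[1,2-c][1,3,2]oxazaborole [Me-CBS, C18H20BNO] (0.3 equiv, enantiomer chosen for (9S)-21), catecholborane (2 equiv), toluene, −78 °C; MeOH, pH 7 buffer
Reagents that add atoms: none
Why: Corey–Bakshi–Shibata 1,2-reduction of the enone carbonyl; catecholborane is used because it does not hydroborate the trisubstituted alkenes at −78 °C. The oxazaborolidine should bind the carbonyl oxygen on the side of the smaller, unbranched alkenyl carbon C2, away from the branched C4, and its enantiomer is chosen to deliver hydride to the Re face of C3, giving 9S. This is also the face anti to the C4–C5 ring bond and past C4–H, so catalyst and substrate preferences should reinforce each other and place O3 cis to the isopropyl group and to O5.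

Step 11
Reactants: 21 (1R,3Z,7Z,9S,10S)-9-hydroxy-3,7-dimethyl-10-(propan-2-yl)cyclodeca-3,7-dien-1-yl 4-[(tert-butyldimethylsilyl)oxy]benzoate
Product: 22 (1R,3Z,7Z,9S,10S)-9-hydroxy-3,7-dimethyl-10-(propan-2-yl)cyclodeca-3,7-dien-1-yl 4-hydroxybenzoate
Conditions: Bu4NF (1.2 equiv), AcOH (1.5 equiv), THF, 0 °C
Reagents that add atoms: none
Why: Fluoride-induced cleavage of an aryl silyl ether, which is fast because phenoxide is a good leaving group from silicon. Acetic acid buffering prevents alkoxide-mediated acyl migration from O5 to O3 and ester cleavage; no stereocentre is touched.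

## Compound list

1 | (1Z,5Z)-1,5-dimethylcycloocta-1,5-diene | C/C1=C/CC/C(C)=C\CC1 | starting material
2 | rac-(4Z)-1,5-dimethyl-9-oxabicyclo[6.1.0]non-4-ene (cis-epoxide; one enantiomer drawn) | C[C@@]12CC/C=C(C)\CC[C@@H]1O2 | intermediate
3 | rac-trans-(5Z)-1,5-dimethyl-2-(phenylselanyl)cyclooct-5-en-1-ol (one enantiomer drawn) | C[C@@]1(O)CC/C=C(C)\CC[C@H]1[Se]c1ccccc1 | intermediate (not isolated)
4 | rac-trans-(5Z)-1,5-dimethyl-2-(phenylseleninyl)cyclooct-5-en-1-ol (mixture at selenium) | C[C@@]1(O)CC/C=C(C)\CC[C@H]1[Se](=O)c1ccccc1 | intermediate (not isolated)
5 | rac-(2Z,5Z)-1,5-dimethylcycloocta-2,5-dien-1-ol (one enantiomer drawn) | C[C@]1(O)/C=C\C/C(C)=C\CC1 | intermediate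
6 | (2Z,6Z)-3,7-dimethylcycloocta-2,6-dien-1-one | C/C1=C/C(=O)C/C(C)=C\CC1 | intermediate
7 | lithium 3,7-dimethylcycloocta-1,3,7-trien-1-olate (all ring alkenes cis) | C/C1=C/C([O-])=C\C(C)=C/CC1.[Li+] | intermediate (not isolated)
8 | trimethyl[(3,7-dimethylcycloocta-1,3,7-trien-1-yl)oxy]silane (all ring alkenes cis) | C/C1=C/C(O[Si](C)(C)C)=C\C(C)=C/CC1 | intermediate
9 | 3-methylbutanoyl chloride (isovaleryl chloride) | CC(C)CC(Cl)=O | starting material
10 | 3-methylbut-1-en-1-one (isopropylketene) | CC(C)C=C=O | intermediate (not isolated)
11 | rac-3,7-dimethyl-10-(propan-2-yl)-1-[(trimethylsilyl)oxy]bicyclo[6.2.0]deca-2,6-dien-9-one (cis-fused; isopropyl trans to the silyloxy group; one enantiomer drawn) | C/C1=C/[C@@]2(O[Si](C)(C)C)[C@@H](C(C)C)C(=O)[C@H]2/C(C)=C\CC1 | intermediate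
12 | tetrabutylammonium 3,7-dimethyl-9-oxo-10-(propan-2-yl)bicyclo[6.2.0]deca-2,6-dien-1-olate (configuration as in 11) | C/C1=C/[C@@]2([O-])[C@@H](C(C)C)C(=O)[C@H]2/C(C)=C\CC1.CCCC[N+](CCCC)(CCCC)CCCC | intermediate (not isolated)
13 | tetrabutylammonium C5/C6 enolate of 14 (drawn as the C6 carbanion resonance form) | C/C1=C/C(=O)C(C(C)C)C(=O)[CH-]/C(C)=C\CC1.CCCC[N+](CCCC)(CCCC)CCCC | intermediate (not isolated)
14 | (4Z,8Z)-5,9-dimethyl-2-(propan-2-yl)cyclodeca-4,8-diene-1,3-dione (C2 of this name, ring atom C4, configurationally labile) | C/C1=C/C(=O)C(C(C)C)C(=O)C/C(C)=C\CC1 | intermediate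
15 | (2Z,6Z,9R,10R)-9-hydroxy-3,7-dimethyl-10-(propan-2-yl)cyclodeca-2,6-dien-1-one | C/C1=C/C(=O)[C@H](C(C)C)[C@H](O)C/C(C)=C\CC1 | intermediate
16 | 4-hydroxybenzoic acid | O=C(O)c1ccc(O)cc1 | starting material
17 | tert-butyldimethylsilyl 4-[(tert-butyldimethylsilyl)oxy]benzoate | CC(C)(C)[Si](C)(C)OC(=O)c1ccc(O[Si](C)(C)C(C)(C)C)cc1 | intermediate (not isolated)
18 | 4-[(tert-butyldimethylsilyl)oxy]benzoic acid | CC(C)(C)[Si](C)(C)Oc1ccc(C(=O)O)cc1 | intermediate
19 | 4-[(tert-butyldimethylsilyl)oxy]benzoyl chloride | CC(C)(C)[Si](C)(C)Oc1ccc(C(Cl)=O)cc1 | intermediate (not isolated)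
20 | (1R,3Z,7Z,10R)-3,7-dimethyl-9-oxo-10-(propan-2-yl)cyclodeca-3,7-dien-1-yl 4-[(tert-butyldimethylsilyl)oxy]benzoate | C/C1=C/C(=O)[C@H](C(C)C)[C@H](OC(=O)c2ccc(O[Si](C)(C)C(C)(C)C)cc2)C/C(C)=C\CC1 | intermediate
21 | (1R,3Z,7Z,9S,10S)-9-hydroxy-3,7-dimethyl-10-(propan-2-yl)cyclodeca-3,7-dien-1-yl 4-[(tert-butyldimethylsilyl)oxy]benzoate | C/C1=C/[C@H](O)[C@H](C(C)C)[C@H](OC(=O)c2ccc(O[Si](C)(C)C(C)(C)C)cc2)C/C(C)=C\CC1 | intermediate
22 | (1R,3Z,7Z,9S,10S)-9-hydroxy-3,7-dimethyl-10-(propan-2-yl)cyclodeca-3,7-dien-1-yl 4-hydroxybenzoate | C/C1=C/[C@H](O)[C@H](C(C)C)[C@H](OC(=O)c2ccc(O)cc2)C/C(C)=C\CC1 | target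

## Step count and least certain steps

Total step count: 11. Longest linear sequence: 10 steps (steps 1 to 7 and 9 to 11, from 1); step 8 is a one-step branch from 16.

**Step 6 (key step).** The most likely failure is loss of selectivity in the fragmentation: the aldolate may also cut C3–C4, keeping the eight-membered ring. The ring-opened enolate may also, before it is protonated, move C7=C8 into conjugation or add across the ring to the enone, because a free enolate is present in a basic medium. The fallback avoids any free enolate. It sets out from 11, which is desilylated by acid methanolysis (citric acid, MeOH, 0 °C) to the free cyclobutanol, rac-1-hydroxy-3,7-dimethyl-10-(propan-2-yl)bicyclo[6.2.0]deca-2,6-dien-9-one F1. F1 is then opened through its enol in acetic acid/water/2-propanol at 60–70 °C, the acidic protocol under which such adducts are known to ring-expand, and the route is rejoined at 14.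

**Step 5.** The most likely failure is that dimerisation of the monoalkylketene 10, catalysed by the amine salt, outruns cycloaddition to the hindered, fully substituted enol carbon. Heating to compensate is not possible because the triene 8 would electrocyclise. The fallback uses a more electrophilic ketene and starts from 8:
- 2-chloro-3-methylbutanoyl chloride and Et3N give 2-chloro-3-methylbut-1-en-1-one (chloro(isopropyl)ketene) F2.
- F2 adds to 8 to give the chloro adduct, rac-10-chloro-3,7-dimethyl-10-(propan-2-yl)-1-[(trimethylsilyl)oxy]bicyclo[6.2.0]deca-2,6-dien-9-one F3.
- Zinc dust in acetic acid/2-propanol at 0 °C removes the chlorine reductively and returns the route to 11, together with its C10 epimer F4; both converge on 14.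

The chlorine must be removed before fluoride is applied, since a chlorine on C4 would steer the retro-aldol toward C3–C4.

**Step 7.** The most likely failure is delivery of hydride to the wrong face relative to the isopropyl group, so that the hydroxyl ends trans to it, as in open-chain 2-alkyl-1,3-diketones, because the ring conformation and not the Felkin–Anh preference decides. A lesser risk is that C4 epimerises too slowly for an efficient dynamic resolution. The fallback accepts the trans series. Starting from 14, the (R,R)-ligand is used so that the trans product is (2Z,6Z,9S,10R)-9-hydroxy-3,7-dimethyl-10-(propan-2-yl)cyclodeca-2,6-dien-1-one F5, with C10 correct and C9 inverted. F5 is esterified with inversion by Mitsunobu reaction with acid 18 (PPh3, diisopropyl azodicarboxylate, toluene, 0 °C). This rejoins the route at 20 and replaces step 9.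

**Step 10.** The most likely failure is poor facial selectivity at C3 if the catalyst preference and the ring conformation are mismatched, or if the alkenyl group competes with C4 as the large substituent. The fallback relies on inversion instead of reagent control and starts from 20:
- Luche reduction (NaBH4, CeCl3·7H2O, MeOH, −78 °C) gives whichever C9 alcohol the substrate prefers.
- If that is the 9-epimer, (1R,3Z,7Z,9R,10S)-9-hydroxy-3,7-dimethyl-10-(propan-2-yl)cyclodeca-3,7-dien-1-yl 4-[(tert-butyldimethylsilyl)oxy]benzoate F6, it is inverted by Mitsunobu reaction with chloroacetic acid to the 9-O-chloroacetate of 21, F7.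
- The chloroacetate is removed selectively with thiourea (NaHCO3, EtOH, rt), rejoining the route at 21.

**Step 2.** The most likely failure is slow SN2 opening of the hindered medium-ring epoxide, which gives time for elimination or transannular side reactions and for incomplete conversion. The fallback gives up the regiochemical guarantee for brevity. From 1, direct allylic oxidation with CrO3/3,5-dimethylpyrazole (CH2Cl2, −20 °C) is expected to favour the CH2 next to the =CH terminus. After chromatographic removal of the 2,6-dimethyl regioisomer and over-oxidised material, the route is rejoined at 6, replacing steps 1 to 3.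

## Further compounds

F1 | step 6 | rac-1-hydroxy-3,7-dimethyl-10-(propan-2-yl)bicyclo[6.2.0]deca-2,6-dien-9-one (configuration as in 11) | C/C1=C/[C@@]2(O)[C@@H](C(C)C)C(=O)[C@H]2/C(C)=C\CC1
F2 | step 5 | 2-chloro-3-methylbut-1-en-1-one (chloro(isopropyl)ketene) | CC(C)C(Cl)=C=O
F3 | step 5 | rac-10-chloro-3,7-dimethyl-10-(propan-2-yl)-1-[(trimethylsilyl)oxy]bicyclo[6.2.0]deca-2,6-dien-9-one (cis-fused, mixture at C10) | C/C1=C/[C@@]2(O[Si](C)(C)C)C(Cl)(C(C)C)C(=O)[C@H]2/C(C)=C\CC1
F4 | step 5 | C10 epimer of 11 (cis-fused, isopropyl cis to the silyloxy group) | C/C1=C/[C@@]2(O[Si](C)(C)C)[C@H](C(C)C)C(=O)[C@H]2/C(C)=C\CC1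
F5 | step 7 | (2Z,6Z,9S,10R)-9-hydroxy-3,7-dimethyl-10-(propan-2-yl)cyclodeca-2,6-dien-1-one | C/C1=C/C(=O)[C@H](C(C)C)[C@@H](O)C/C(C)=C\CC1
F6 | step 10 | (1R,3Z,7Z,9R,10S)-9-hydroxy-3,7-dimethyl-10-(propan-2-yl)cyclodeca-3,7-dien-1-yl 4-[(tert-butyldimethylsilyl)oxy]benzoate | C/C1=C/[C@@H](O)[C@H](C(C)C)[C@H](OC(=O)c2ccc(O[Si](C)(C)C(C)(C)C)cc2)C/C(C)=C\CC1
F7 | step 10 | 9-O-chloroacetate of 21 (ring configuration as in 21) | C/C1=C/[C@H](OC(=O)CCl)[C@H](C(C)C)[C@H](OC(=O)c2ccc(O[Si](C)(C)C(C)(C)C)cc2)C/C(C)=C\CC1
F0 | step 2 | none | none
A1 | alternative 1 | ten-membered (Z,Z)-diene with C3 tert-butyldimethylsilyl ether, C5 4-methoxybenzyl ether and C9 phenylsulfonyl group (either C9 epimer) | C/C1=C/[C@H](O[Si](C)(C)C(C)(C)C)[C@H](C(C)C)[C@H](OCc2ccc(OC)cc2)C/C(C)=C\C(S(=O)(=O)c2ccccc2)C1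
A2 | alternative 1 | open-chain (Z,Z)-dienyl bromo sulfone (C10 allylic bromide, C9 phenylsulfonylmethylene, C3 silyl ether, C5 4-methoxybenzyl ether) | BrC/C(C)=C\[C@H](O[Si](C)(C)C(C)(C)C)[C@H](C(C)C)[C@H](OCc1ccc(OC)cc1)C/C(C)=C\CS(=O)(=O)c1ccccc1
A3 | alternative 2 | ten-membered (Z,Z)-diene with free C3 hydroxyl, C4 isopropenyl and C5-epimeric triethylsilyl ether | C/C1=C/[C@H](O)[C@H](C(C)=C)[C@@H](O[Si](CC)(CC)CC)C/C(C)=C\CC1
A4 | alternative 2 | thirteen-membered diallyl ether (O between C3 and C12, Z alkenes C1=C2, C4=C11 and C7=C8, C5 triethylsilyl ether) | C/C1=C/COC/C(C)=C\[C@@H](O[Si](CC)(CC)CC)C/C(C)=C\CC1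
A5 | alternative 3 | (Z,Z)-cyclodecadienone with C3 ketone, C4 isopropyl and C5 4-methoxybenzyl ether | C/C1=C/C(=O)[C@H](C(C)C)[C@H](OCc2ccc(OC)cc2)C/C(C)=C\CC1
A6 | alternative 3 | cis-fused hydroazulene (C3–C7 bond) with C3 tertiary allylic alcohol, C7 methyl, C8 mesylate anti-periplanar to C3–C7, C4 isopropyl and C5 4-methoxybenzyl ether | C/C1=C/[C@]2(O)[C@H](C(C)C)[C@H](OCc3ccc(OC)cc3)C[C@]2(C)[C@H](OS(C)(=O)=O)CC1
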